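**Plan**

1. Numbering (cembrane): ring C1–C14; C15 (CH–CH3) on C1; C16 = lactone C=O bound to O3; C17–C20 = carbons on C15, C4, C8, C12. C3–O and C1 are 1,3-related ring atoms, so the lactone ring O3–C16–C15–C1–C2–C3 is six-membered, and a C15 radical held on O3 through a C16 acetal reaches C1 of a C1=C14 ring alkene in the 6-exo mode.
2. Cuts, in retrosynthetic order: epoxide O at C11/C12; C16 lactone to ethyl acetal; C15–C1 (radical cyclisation); O3–C16 and C15–Br (bromoacetal); C1=C14 (ring-closing metathesis); C7–C8 (alkenyllithium plus δ-lactone); C2–C3 (allylboration); C12–C13 (Zr/Cu allylation).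
3. Forward: fragment A (lactone 11, C1–C7) from (S)-linalool in five steps; fragment B (hydrazone 19, C8–C14) in four; joined at C7–C8; the 14-membered ring by metathesis; the six-membered acetal ring by the radical step; the epoxide last.
4. Stereochemistry: C4 from (S)-linalool; C3 by reagent-controlled allylboration matched with the Felkin–Anh preference; C7 by CBS reduction; C1 relayed from C3 through the chair 6-exo transition state; C15 by equilibration of the lactone; C11/C12 by Shi epoxidation of the E alkene, whose geometry comes from syn hydrozirconation.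
5. Protection: O4 as TBS ether from step 1 to step 18. It must stay blocked until C16 is a lactone, because a free O4–H would trap the C16 acetal or aldehyde as an internal bicyclic acetal. O7 as TBDPS ether; O3 masked as the δ-lactone until the coupling.

Key step: step 15

Assumption: (S)-linalool of high enantiomeric purity is taken as the commercial material; the C1=C14 geometry from step 13 and the two new centres of the bromoacetal are carried as mixtures because steps 15–17 erase or correct them.

**Fragment A**

Step 1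
Reactants: 1 (S)-linalool
Product: 2 linalool tert-butyldimethylsilyl ether
Conditions: TBSOTf, 2,6-lutidine, CH2Cl2, −78 → 0 °C
Reagents that add atoms: tert-butyldimethylsilyl triflate, CC(C)(C)[Si](C)(C)OS(=O)(=O)C(F)(F)F
Why: Silylation of a tertiary alcohol with a silyl triflate and a hindered pyridine base leaves the C4 stereocentre untouched and installs a bulky, non-chelating ether that should survive every step up to step 18.

Step 2
Reactants: 2 linalool tert-butyldimethylsilyl ether
Product: 4 (4S)-4-[(tert-butyldimethylsilyl)oxy]-4-methylhex-5-enal, via ozonide 3 (not isolated)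
Conditions: O3 (1 equiv, Sudan Red 7B end-point), CH2Cl2, −78 °C; then PPh3, −78 °C → rt
Reagents that add atoms: ozone, [O-][O+]=O
Why: Chemoselective ozonolysis, in which ozone attacks the electron-rich trisubstituted alkene well before the hindered vinyl group next to the silyloxy carbon, the dye marks the end-point and PPh3 reduces ozonide 3 to the aldehyde.

Step 3
Reactants: 4 (4S)-4-[(tert-butyldimethylsilyl)oxy]-4-methylhex-5-enal
Product: 5 methyl (4S)-4-[(tert-butyldimethylsilyl)oxy]-4-methylhex-5-enoate
Conditions: N-iodosuccinimide, K2CO3, MeOH, rt, dark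
Reagents that add atoms: methanol, CO
Why: Oxidative esterification of an aldehyde, in which the methanol hemiacetal is oxidised through its hypoiodite, fixes C7 at the acid level so that it differs from the C3 aldehyde made next; the deactivated vinyl group should not compete.

Step 4
Reactants: 5 methyl (4S)-4-[(tert-butyldimethylsilyl)oxy]-4-methylhex-5-enoate
Product: 7 methyl (4S)-4-[(tert-butyldimethylsilyl)oxy]-4-methyl-5-oxopentanoate, via ozonide 6 (not isolated)
Conditions: O3, CH2Cl2, −78 °C; then PPh3, −78 °C → rt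
Reagents that add atoms: ozone, [O-][O+]=O
Why: Ozonolysis with reductive work-up turns the remaining vinyl group into the C3 aldehyde, which has no α-hydrogen and cannot epimerise.

Step 5
Reactants: 7 methyl (4S)-4-[(tert-butyldimethylsilyl)oxy]-4-methyl-5-oxopentanoate; 8 allylmagnesium bromide
Product: 11 (5S,6R)-5-[(tert-butyldimethylsilyl)oxy]-5-methyl-6-(prop-2-en-1-yl)oxan-2-one, via borinate 9 (not isolated), via hydroxy ester 10 (not isolated)
Conditions: (+)-Ipc2BOMe (the borinate from (−)-α-pinene), 8, Et2O, 0 °C → rt; then 7, −78 °C; then NaBO3·4H2O, THF/H2O, rt; then pyridinium p-toluenesulfonate (cat.), PhH, 60 °C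
Reagents that add atoms: none
Why: Brown allylboration through a closed chair transition state adds allyl to the aldehyde face that the α-silyloxy centre also prefers (Felkin–Anh, matched pair) and so sets C3 as R (3,4-anti), after which δ-hydroxy ester 10 closes under acid catalysis to the six-membered lactone that masks O3 and makes C7 an acylating centre.

**Fragment B**

Step 6
Reactants: 12 2-(2-bromoethyl)-2-methyl-1,3-dioxolane; 13 1-propynyllithium
Product: 14 2-methyl-2-(pent-3-yn-1-yl)-1,3-dioxolane
Conditions: THF/DMPU, −20 °C → rt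
Reagents that add atoms: none
Why: SN2 alkylation of a lithium acetylide by a primary bromide in a dipolar cosolvent, with the ketone kept as its ketal.

Step 7
Reactants: 14 2-methyl-2-(pent-3-yn-1-yl)-1,3-dioxolane; 15 allyl bromide
Product: 17 2-methyl-2-[(3E)-4-methylhepta-3,6-dien-1-yl]-1,3-dioxolane, via alkenylzirconocene 16 (not isolated)
Conditions: Cp2Zr(H)Cl (1.6 equiv), THF, 50 °C; then 15 (3 equiv), CuCl (10 mol %), 0 °C → rt
Reagents that add atoms: none
Why: Syn hydrozirconation with an excess of the hydride equilibrates zirconium to the alkyne carbon bearing the small methyl group, and copper-catalysed allylation of alkenylzirconocene 16 proceeds with retention, so the E geometry of C11=C12 follows from the syn addition while the excess allyl bromide destroys residual Zr–H.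

Step 8
Reactants: 17 2-methyl-2-[(3E)-4-methylhepta-3,6-dien-1-yl]-1,3-dioxolane
Product: 18 (5E)-6-methylnona-5,8-dien-2-one
Conditions: 1 M aq. HCl, THF, rt
Reagents that add atoms: water, O
Why: Acid-catalysed hydrolysis of the dioxolane of a methyl ketone is fast at room temperature and should leave the isolated alkenes alone.

Step 9
Reactants: 18 (5E)-6-methylnona-5,8-dien-2-one
Product: 19 2,4,6-triisopropylbenzenesulfonyl hydrazone of 18
Conditions: 2,4,6-triisopropylbenzenesulfonohydrazide, HCl (cat.), THF, rt
Reagents that add atoms: 2,4,6-triisopropylbenzenesulfonohydrazide, CC(C)c1cc(C(C)C)c(S(=O)(=O)NN)c(C(C)C)c1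
Why: Condensation of a ketone with an arenesulfonyl hydrazide gives the Shapiro precursor, and the ortho isopropyl groups prevent ring lithiation in the next step.

**Coupling, macrocycle and key step**

Step 10
Reactants: 19 sulfonyl hydrazone of fragment B (1.3 equiv); 11 lactone of fragment A
Product: 22 (4R,5S,12E)-5-[(tert-butyldimethylsilyl)oxy]-4-hydroxy-5,13-dimethyl-9-methylidenehexadeca-1,12,15-trien-8-one, via alkenyllithium 20 (not isolated), via lithium lactolate 21 (not isolated)
Conditions: 19, n-BuLi (2.05 equiv per hydrazone), THF, −78 → 0 °C; then 11, −78 °C; sat. aq. NH4Cl, −78 °C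
Reagents that add atoms: none
Why: Shapiro reaction, in which the dianion formed at the methyl group loses sulfinate and N2 on warming to give alkenyllithium 20, which adds once to the δ-lactone because lactolate 21 is stable at −78 °C, so the C7–C8 bond and the enone form together and O3–H is released only on quenching.

Step 11
Reactants: 22 hydroxy enone
Product: 23 (4R,5S,8R,12E)-5-[(tert-butyldimethylsilyl)oxy]-5,13-dimethyl-9-methylidenehexadeca-1,12,15-triene-4,8-diol
Conditions: (3aS)-1-methyl-3,3-diphenyltetrahydro-1H,3H-pyrrolo[1,2-c][1,3,2]oxazaborole ((S)-2-methyl-CBS-oxazaborolidine, 0.3 equiv), catecholborane (3 equiv), PhMe, −78 °C; then MeOH, aq. NaHCO3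
Reagents that add atoms: none
Why: Corey–Bakshi–Shibata reduction, in which the α-branched alkenyl group acts as the large substituent and the (S)-catalyst delivers hydride to the face that gives the (7R)-allylic alcohol (the sense in which acetophenone gives (R)-1-phenylethanol), while catecholborane at −78 °C should not hydroborate the terminal alkenes.

Step 12
Reactants: 23 diol
Product: 24 (4R,5S,8R,12E)-5-[(tert-butyldimethylsilyl)oxy]-8-[(tert-butyldiphenylsilyl)oxy]-5,13-dimethyl-9-methylidenehexadeca-1,12,15-trien-4-ol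
Conditions: TBDPSCl, imidazole, 4-(dimethylamino)pyridine (cat.), DMF, 0 °C → rt
Reagents that add atoms: tert-butyldiphenylsilyl chloride, CC(C)(C)[Si](Cl)(c1ccccc1)c1ccccc1
Why: Silylation with a bulky silyl chloride and imidazole discriminates on steric grounds, so the allylic C7 hydroxyl reacts while the C3 hydroxyl next to the quaternary silyloxy carbon stays free for step 14, and the diphenylsilyl ether tolerates the acid of step 16.

Step 13
Reactants: 24 triene alcohol
Product: 25 (1R,6E,11R,14S)-14-[(tert-butyldimethylsilyl)oxy]-11-[(tert-butyldiphenylsilyl)oxy]-6,14-dimethyl-10-methylidenecyclotetradeca-3,6-dien-1-ol (E/Z mixture at the new alkene)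
Conditions: (H2IMes)(PCy3)Cl2Ru=CHPh (second-generation Grubbs catalyst, 10 mol %), 1,4-benzoquinone (10 mol %), CH2Cl2 (1 mM), 40 °C
Reagents that add atoms: none
Why: Ring-closing metathesis of the two monosubstituted terminal alkenes at high dilution closes the 14-membered ring at C1=C14, the hindered 1,1-disubstituted and the trisubstituted alkenes being inert (a seven-membered ring through C8 would have to hold the E alkene) and benzoquinone suppressing migration of the skipped diene.

Step 14
Reactants: 25 macrocyclic homoallylic alcohol; 26 ethyl 1-propenyl ether (5 equiv)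
Product: 27 2-bromo-1-ethoxypropyl mixed acetal of 25 at O3 (four isomers at the acetal and bromide carbons)
Conditions: N-bromosuccinimide (1.5 equiv), CH2Cl2, −40 → 0 °C
Reagents that add atoms: N-bromosuccinimide, O=C1CCC(=O)N1Br
Why: Bromoetherification of the electron-rich enol ether, in which bromine is delivered to the β-carbon and the resulting oxocarbenium ion is captured by the only free hydroxyl (O3), should be much faster than any reaction of the three unactivated alkenes and gives the Ueno–Stork precursor.

Step 15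
Reactants: 27 macrocyclic bromoacetal
Product: 28 (1R,3R,4S,7R,11E,15S)-4-[(tert-butyldimethylsilyl)oxy]-7-[(tert-butyldiphenylsilyl)oxy]-16-ethoxy-3,16-epoxycembra-8(19),11-diene (epimers at C16; minor C15 epimer carried along)
Conditions: Bu3SnH (1.4 equiv) and azobis(isobutyronitrile) (0.2 equiv) added over 8 h by syringe pump, PhH (2 mM), 80 °C
Reagents that add atoms: none
Why: The tin radical abstracts bromine from C15, the secondary C15 radical adds to C1 of the C1=C14 alkene, and the C14 radical so formed takes hydrogen from Bu3SnH to carry the chain. The closest known reaction is the Ueno–Stork bromoacetal cyclisation of homoallylic alcohols in its 6-exo variant, here with the homoallylic unit C3–C2–C1=C14 embedded in a 14-membered ring. The ring closed is the six-membered acetal ring O3–C16–C15–C1–C2–C3, formed 6-exo-trig. C1 is set by the chair transition state in which the C3–C4 bond and the C1–C14 bond are both equatorial, which places C14 cis to C4 (1R from 3R); C15 should form mainly with its methyl group equatorial but is not relied on because step 17 equilibrates it, and the C16 epimers converge in step 16. The step needs ring closure to outrun direct reduction of the C15 radical and 1,5-hydrogen transfer from the allylic C2–H, which is addressed by keeping the tin hydride concentration very low and by the acetal tether with its short C–O bonds and no ester rotamer barrier. The C14 radical has no competing cyclisation, since attack on C11=C12 or on the C8 methylidene would need a three-, four- or strained medium ring, and both alkene geometries converge because C1 and C14 become sp3.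

**Endgame**

Step 16
Reactants: 28 bicyclic ethyl acetal
Product: 30 (1R,3R,4S,7R,11E)-4-[(tert-butyldimethylsilyl)oxy]-7-[(tert-butyldiphenylsilyl)oxy]cembra-8(19),11-dien-16,3-olide as a mixture of C15 epimers, via lactol 29 (not isolated)
Conditions: CrO3, H2SO4, H2O, acetone, 0 °C (Jones oxidation)
Reagents that add atoms: water, O
Why: Jones oxidation of a cyclic O-ethyl acetal, by acid hydrolysis to lactol 29 and chromic acid oxidation in the same flask, gives the δ-lactone while O4 stays silylated so that no internal bicyclic acetal can form, and both silyl ethers and both alkenes should tolerate the short exposure at 0 °C.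

Step 17
Reactants: 30 lactone as C15 epimer mixture
Product: 31 (1R,3R,4S,7R,11E,15S)-4-[(tert-butyldimethylsilyl)oxy]-7-[(tert-butyldiphenylsilyl)oxy]cembra-8(19),11-dien-16,3-olide
Conditions: DBU, PhMe, 80 °C
Reagents that add atoms: none
Why: Base-mediated epimerisation through the lactone enolate should lead to the thermodynamic epimer, in which the C15 methyl group is equatorial and trans to C14 on a lactone ring whose other two substituents (C4 on C3, C14 on C1) are already equatorial.

Step 18
Reactants: 31 (15S)-lactone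
Product: 32 (1R,3R,4S,7R,11E,15S)-4,7-dihydroxycembra-8(19),11-dien-16,3-olide
Conditions: Bu4NF (6 equiv), THF, 50 °C; aq. NH4Cl work-up
Reagents that add atoms: none
Why: Fluoride-induced desilylation cleaves both silyl ethers, the hindered tertiary ether needing the warming, and any lactone opened by adventitious hydroxide should reclose to the six-membered ring on the mildly acidic work-up.

Step 19
Reactants: 32 dihydroxy lactone
Product: 33 (1R,3R,4S,7R,11S,12S,15S)-11,12-epoxy-4,7-dihydroxycembr-8(19)-en-16,3-olide (CNP0262409.1)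
Conditions: 1,2:4,5-di-O-isopropylidene-β-L-erythro-2,3-hexodiulo-2,6-pyranose (the L-fructose-derived enantiomer of the Shi ketone, 0.3 equiv), Oxone (2KHSO5·KHSO4·K2SO4), K2CO3, Bu4NHSO4 (cat.), MeCN/dimethoxymethane, aq. Na2B4O7/Na2EDTA buffer, 0 °C
Reagents that add atoms: potassium peroxymonosulfate (active component of Oxone), [K+].[O-]S(=O)(=O)OO
Why: Shi epoxidation, in which the chiral dioxirane attacks the electron-rich trisubstituted C11=C12 alkene much faster than the 1,1-disubstituted allylic alkene, and the L-series ketone (the mirror image of the catalyst that gives (R,R)-epoxides from E-trisubstituted alkenes) should deliver oxygen to the face that gives the (11S,12S)-epoxide.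

**Compound list**

1 | (S)-linalool, (3S)-3,7-dimethylocta-1,6-dien-3-ol | C=C[C@@](C)(O)CCC=C(C)C | starting material
2 | tert-butyl{[(3S)-3,7-dimethylocta-1,6-dien-3-yl]oxy}dimethylsilane | C=C[C@@](C)(O[Si](C)(C)C(C)(C)C)CCC=C(C)C | intermediate
3 | 3-{(3S)-3-[(tert-butyldimethylsilyl)oxy]-3-methylpent-4-en-1-yl}-5,5-dimethyl-1,2,4-trioxolane (ozonide, formed in the flask, mixture at the ring carbon) | C=C[C@@](C)(O[Si](C)(C)C(C)(C)C)CCC1OOC(C)(C)O1 | intermediate
4 | (4S)-4-[(tert-butyldimethylsilyl)oxy]-4-methylhex-5-enal | C=C[C@@](C)(O[Si](C)(C)C(C)(C)C)CCC=O | intermediate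
5 | methyl (4S)-4-[(tert-butyldimethylsilyl)oxy]-4-methylhex-5-enoate | C=C[C@@](C)(O[Si](C)(C)C(C)(C)C)CCC(=O)OC | intermediate
6 | methyl (4S)-4-[(tert-butyldimethylsilyl)oxy]-4-(1,2,4-trioxolan-3-yl)pentanoate (ozonide, formed in the flask, mixture at the ring carbon) | C1(OOCO1)[C@@](C)(O[Si](C)(C)C(C)(C)C)CCC(=O)OC | intermediate
7 | methyl (4S)-4-[(tert-butyldimethylsilyl)oxy]-4-methyl-5-oxopentanoate | O=C[C@@](C)(O[Si](C)(C)C(C)(C)C)CCC(=O)OC | intermediate
8 | allylmagnesium bromide | C=CC[Mg]Br | starting material
9 | methyl (4S,5R)-4-[(tert-butyldimethylsilyl)oxy]-5-[(diisopinocampheylboranyl)oxy]-4-methyloct-7-enoate (borinate, formed in the flask) | C=CC[C@@H](OB([C@H]1C[C@H]2C[C@@H]([C@@H]1C)C2(C)C)[C@H]1C[C@H]2C[C@@H]([C@@H]1C)C2(C)C)[C@@](C)(O[Si](C)(C)C(C)(C)C)CCC(=O)OC | intermediate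
10 | methyl (4S,5R)-4-[(tert-butyldimethylsilyl)oxy]-5-hydroxy-4-methyloct-7-enoate (formed in the flask) | C=CC[C@@H](O)[C@@](C)(O[Si](C)(C)C(C)(C)C)CCC(=O)OC | intermediate
11 | (5S,6R)-5-[(tert-butyldimethylsilyl)oxy]-5-methyl-6-(prop-2-en-1-yl)oxan-2-one (fragment A; ring O = O3, C=O = C7) | C=CC[C@H]1OC(=O)CC[C@]1(C)O[Si](C)(C)C(C)(C)C | intermediate
12 | 2-(2-bromoethyl)-2-methyl-1,3-dioxolane | CC1(CCBr)OCCO1 | starting material
13 | 1-propynyllithium | CC#C[Li] | starting material
14 | 2-methyl-2-(pent-3-yn-1-yl)-1,3-dioxolane | CC#CCCC1(C)OCCO1 | intermediate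
15 | allyl bromide | C=CCBr | starting material
16 | chlorobis(cyclopentadienyl)[(2E)-5-(2-methyl-1,3-dioxolan-2-yl)pent-2-en-2-yl]zirconium (formed in the flask) | C/C(=C\CCC1(C)OCCO1)[Zr](Cl)(C1C=CC=C1)C1C=CC=C1 | intermediate
17 | 2-methyl-2-[(3E)-4-methylhepta-3,6-dien-1-yl]-1,3-dioxolane | C=CC/C(C)=C/CCC1(C)OCCO1 | intermediate
18 | (5E)-6-methylnona-5,8-dien-2-one | CC(=O)CC/C=C(C)/CC=C | intermediate
19 | N'-[(5E)-6-methylnona-5,8-dien-2-ylidene]-2,4,6-tri(propan-2-yl)benzenesulfonohydrazide (fragment B) | CC(CC/C=C(C)/CC=C)=NNS(=O)(=O)c1c(C(C)C)cc(C(C)C)cc1C(C)C | intermediate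
20 | [(5E)-6-methylnona-1,5,8-trien-2-yl]lithium (formed in the flask) | [Li]C(=C)CC/C=C(C)/CC=C | intermediate
21 | lithium (5S,6R)-5-[(tert-butyldimethylsilyl)oxy]-5-methyl-2-[(5E)-6-methylnona-1,5,8-trien-2-yl]-6-(prop-2-en-1-yl)oxan-2-olate (formed in the flask, mixture at C2 of the ring) | C=CC[C@H]1OC([O-])(C(=C)CC/C=C(C)/CC=C)CC[C@]1(C)O[Si](C)(C)C(C)(C)C.[Li+] | intermediate
22 | (4R,5S,12E)-5-[(tert-butyldimethylsilyl)oxy]-4-hydroxy-5,13-dimethyl-9-methylidenehexadeca-1,12,15-trien-8-one | C=CC[C@@H](O)[C@@](C)(O[Si](C)(C)C(C)(C)C)CCC(=O)C(=C)CC/C=C(C)/CC=C | intermediate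
23 | (4R,5S,8R,12E)-5-[(tert-butyldimethylsilyl)oxy]-5,13-dimethyl-9-methylidenehexadeca-1,12,15-triene-4,8-diol | C=CC[C@@H](O)[C@@](C)(O[Si](C)(C)C(C)(C)C)CC[C@@H](O)C(=C)CC/C=C(C)/CC=C | intermediate
24 | (4R,5S,8R,12E)-5-[(tert-butyldimethylsilyl)oxy]-8-[(tert-butyldiphenylsilyl)oxy]-5,13-dimethyl-9-methylidenehexadeca-1,12,15-trien-4-ol | C=CC[C@@H](O)[C@@](C)(O[Si](C)(C)C(C)(C)C)CC[C@@H](O[Si](c1ccccc1)(c1ccccc1)C(C)(C)C)C(=C)CC/C=C(C)/CC=C | intermediate
25 | (1R,6E,11R,14S)-14-[(tert-butyldimethylsilyl)oxy]-11-[(tert-butyldiphenylsilyl)oxy]-6,14-dimethyl-10-methylidenecyclotetradeca-3,6-dien-1-ol (3E/3Z mixture; ring C1 = cembrane C3, C3=C4 = cembrane C1=C14) | C=C1CC/C=C(C)/CC=CC[C@@H](O)[C@@](C)(O[Si](C)(C)C(C)(C)C)CC[C@H]1O[Si](c1ccccc1)(c1ccccc1)C(C)(C)C | intermediate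
26 | ethyl 1-propenyl ether (E/Z mixture) | CCOC=CC | starting material
27 | 2-bromo-1-ethoxypropyl mixed acetal of 25 at its free hydroxyl (isomers at the acetal and bromide carbons and at C1=C14) | C=C1CC/C=C(C)/CC=CC[C@@H](OC(OCC)C(C)Br)[C@@](C)(O[Si](C)(C)C(C)(C)C)CC[C@H]1O[Si](c1ccccc1)(c1ccccc1)C(C)(C)C | intermediate
28 | (1R,3R,4S,7R,11E,15S)-4-[(tert-butyldimethylsilyl)oxy]-7-[(tert-butyldiphenylsilyl)oxy]-16-ethoxy-3,16-epoxycembra-8(19),11-diene (epimers at C16) | C=C1CC/C=C(C)/CC[C@@H]2C[C@@H](OC(OCC)[C@H]2C)[C@@](C)(O[Si](C)(C)C(C)(C)C)CC[C@H]1O[Si](c1ccccc1)(c1ccccc1)C(C)(C)C | intermediate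
29 | (1R,3R,4S,7R,11E)-4-[(tert-butyldimethylsilyl)oxy]-7-[(tert-butyldiphenylsilyl)oxy]-3,16-epoxycembra-8(19),11-dien-16-ol (lactol, formed in the flask, mixture at C15 and C16) | C=C1CC/C=C(C)/CC[C@@H]2C[C@@H](OC(O)C2C)[C@@](C)(O[Si](C)(C)C(C)(C)C)CC[C@H]1O[Si](c1ccccc1)(c1ccccc1)C(C)(C)C | intermediate
30 | (1R,3R,4S,7R,11E)-4-[(tert-butyldimethylsilyl)oxy]-7-[(tert-butyldiphenylsilyl)oxy]cembra-8(19),11-dien-16,3-olide (C15 epimer mixture) | C=C1CC/C=C(C)/CC[C@@H]2C[C@@H](OC(=O)C2C)[C@@](C)(O[Si](C)(C)C(C)(C)C)CC[C@H]1O[Si](c1ccccc1)(c1ccccc1)C(C)(C)C | intermediate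
31 | (1R,3R,4S,7R,11E,15S)-4-[(tert-butyldimethylsilyl)oxy]-7-[(tert-butyldiphenylsilyl)oxy]cembra-8(19),11-dien-16,3-olide | C=C1CC/C=C(C)/CC[C@@H]2C[C@@H](OC(=O)[C@H]2C)[C@@](C)(O[Si](C)(C)C(C)(C)C)CC[C@H]1O[Si](c1ccccc1)(c1ccccc1)C(C)(C)C | intermediate
32 | (1R,3R,4S,7R,11E,15S)-4,7-dihydroxycembra-8(19),11-dien-16,3-olide | C=C1CC/C=C(C)/CC[C@@H]2C[C@@H](OC(=O)[C@H]2C)[C@@](C)(O)CC[C@H]1O | intermediate
33 | (1R,3R,4S,7R,11S,12S,15S)-11,12-epoxy-4,7-dihydroxycembr-8(19)-en-16,3-olide (CNP0262409.1) | C=C1CC[C@@H]2O[C@@]2(C)CC[C@@H]2C[C@@H](OC(=O)[C@H]2C)[C@@](C)(O)CC[C@H]1O | target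

**Count and risks**

Total step count: 19. Longest linear sequence: 15 steps (steps 1–5 and 10–19, from (S)-linalool); fragment B adds steps 6–9.

Most likely to fail:

Step 15. The 6-exo closure onto an unactivated alkene is slow, so hydrogen transfer from the tin hydride to the uncyclised C15 radical, or a 1,5-hydrogen shift from the allylic C2 position, may outrun ring closure. The fallback sets out from 25 and returns at 28. Alcohol 25 is treated with ethyl 1-propenyl ether and N-iodosuccinimide to give the macrocyclic iodoacetal F1. F1 is cyclised under iodine-atom-transfer conditions ((Bu3Sn)2 (cat.), hν, PhH, 80 °C), where no hydride donor is present, so the C15 radical persists until it closes the ring and the C14 radical takes iodine from a further molecule of F1 to give the C14-iodo bicyclic acetal F2. The iodine is then removed with Bu3SnH and azobis(isobutyronitrile), which gives 28.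

Step 13. Intermolecular metathesis to oligomers, or migration of the terminal C14 double bond of the skipped diene followed by ring contraction, may compete with closure of the 14-membered ring. The fallback sets out from 11 and 18 and returns at 25; it forms C1=C14 between the fragments and closes the ring at C7–C8 instead. Ketone 18 is converted with KN(SiMe3)2 and PhNTf2 (THF, −78 °C) into the kinetic enol triflate F3. Cross-metathesis of lactone 11 with an excess of F3, using (H2IMes)Cl2Ru=CH(2-iPrOC6H4) (second-generation Hoveyda–Grubbs catalyst), gives the linked lactone triflate F4. Reduction with i-Bu2AlH at −78 °C gives the lactol F5. An intramolecular Nozaki–Hiyama–Kishi reaction (CrCl2, NiCl2 (cat.), DMSO/THF, high dilution) on the hydroxy aldehyde form of F5 closes the macrocycle as the C7-epimeric diol F6. MnO2 oxidises only the allylic hydroxyl to the macrocyclic enone F7, reduction as in step 11 gives the (7R)-diol F8, and silylation as in step 12 gives 25.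

Step 10. Proton transfer to the alkenyllithium (from the lactone α-position or the doubly allylic C13 methylene), or collapse of the lactolate followed by a second addition, would erode the coupling. The fallback sets out from 11 and 18 and returns at 22; it uses no organolithium. Lactone 11 is reduced with i-Bu2AlH at −78 °C to the lactol F9. F9 is coupled with the enol triflate F3 (made from 18 as above) under Nozaki–Hiyama–Kishi conditions (CrCl2, NiCl2 (cat.), DMSO) to give the acyclic diol F10 as a mixture at C7. Oxidation of its allylic hydroxyl with MnO2 gives 22.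

**Further compounds**

F1 | step 15 | 2-iodo-1-ethoxypropyl mixed acetal of 25 (iodoacetal, isomer mixture) | C=C1CC/C=C(C)/CC=CC[C@@H](OC(OCC)C(C)I)[C@@](C)(O[Si](C)(C)C(C)(C)C)CC[C@H]1O[Si](c1ccccc1)(c1ccccc1)C(C)(C)C
F2 | step 15 | 14-iodo derivative of bicyclic acetal 28 (mixture at C14 and C16) | C=C1CC/C=C(C)/CC(I)[C@@H]2C[C@@H](OC(OCC)[C@H]2C)[C@@](C)(O[Si](C)(C)C(C)(C)C)CC[C@H]1O[Si](c1ccccc1)(c1ccccc1)C(C)(C)C
F3 | step 13 | (5E)-6-methylnona-1,5,8-trien-2-yl trifluoromethanesulfonate | C=C(OS(=O)(=O)C(F)(F)F)CC/C=C(C)/CC=C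
F4 | step 13 | cross-metathesis product of 11 and F3 (lactone bearing the C1=C14-linked enol triflate chain, E/Z mixture) | C=C(OS(=O)(=O)C(F)(F)F)CC/C=C(C)/CC=CC[C@H]1OC(=O)CC[C@]1(C)O[Si](C)(C)C(C)(C)C
F5 | step 13 | lactol from F4 (mixture at the lactol carbon) | C=C(OS(=O)(=O)C(F)(F)F)CC/C=C(C)/CC=CC[C@H]1OC(O)CC[C@]1(C)O[Si](C)(C)C(C)(C)C
F6 | step 13 | macrocyclic diol, 25 without the diphenylsilyl group, as C7 epimers | C=C1CC/C=C(C)/CC=CC[C@@H](O)[C@@](C)(O[Si](C)(C)C(C)(C)C)CCC1O
F7 | step 13 | macrocyclic enone (C7 ketone of F6) | C=C1CC/C=C(C)/CC=CC[C@@H](O)[C@@](C)(O[Si](C)(C)C(C)(C)C)CCC1=O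
F8 | step 13 | (7R)-macrocyclic diol | C=C1CC/C=C(C)/CC=CC[C@@H](O)[C@@](C)(O[Si](C)(C)C(C)(C)C)CC[C@H]1O
F9 | step 10 | (5S,6R)-5-[(tert-butyldimethylsilyl)oxy]-5-methyl-6-(prop-2-en-1-yl)oxan-2-ol (lactol of 11) | C=CC[C@H]1OC(O)CC[C@]1(C)O[Si](C)(C)C(C)(C)C
F10 | step 10 | diol 23 together with its C7 epimer | C=CC[C@@H](O)[C@@](C)(O[Si](C)(C)C(C)(C)C)CCC(O)C(=C)CC/C=C(C)/CC=C
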